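At 8.0 h, the time of reading, the flask with 0.55 M of D has a number of half-lives of D behind it, and that count places the curve of D.

| setting | birch | oak | flask |
|---|---|---|---|
| D | 0.77 M | 1.2 M | 0.55 M |
| E | 140 mM (held) | 140 mM (held) | 140 mM (held) |
| remark | run made earlier | run made earlier |  |
| time |  |  | 8.0 h |

| run | time / h | X / % | D / % |
|---|---|---|---|
| birch | 1.00 | 5.4 | 38.5 |
| birch | 3.00 | 32.1 | 5.0 |
| birch | 5.00 | 58.9 | 0.3 |
| birch | 8.00 | 86.1 | 0.5 |
| oak | 1.00 | 5.8 | 38.9 |
| oak | 3.00 | 24.4 | 5.8 |
| oak | 5.00 | 43.7 | 3.6 |
| oak | 8.00 | 68.8 | 0 |

(each reading ± 1 percentage point)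

- X at 8.0 h, in percent of the D charged
- concentration of Z in solution at 2.0 h, in percent of saturation
- the change that raises the amount of X at 8.0 h, in percent of the D charged most ("none" if none brings more than 2 percentage points) (south-west / west / none)
- amount of X at 8.0 h, in percent of the D charged, after south-west

- south-west: doubling the saturation concentration of E, all else as stated
- west: doubling the transfer coefficient of E, all else as stated

- the numbers in the tables scatter by 1 percentage point (one standard deviation)
- at the start none of E is in solution
- Z is what E becomes in solution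

1. D starts with the steepest fall of its curve. After 1.00 h the birch run holds 38.5 % and the oak run 38.9 %, which is about the same share from different charges, so the loss reads as first-order decay. Both runs between 1.00 h and 3.00 h give the half-life of D, t½ = 0.703 h, an initial fall of 0.986 h⁻¹ of what is there.

2. X starts nearly flat. By 1.00 h the birch run has lost 61.5 % of its D but shows 5.4 % of X, so D passes through a hidden pool. Let H be the part of the charge that is neither X nor D. At 3.00 h, past the knee of X, birch H reads 62.9 %.

3. By 8.0 h the flask has had 11.4 half-lives, which leaves D at 0.0375 %. The level of X is then the charge less H and this D.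

4. At 8.0 h, H reads 13.4 % in birch and 31.2 % in oak, larger with the larger charge, as the charge to the power 1.90. Carried down to this flask, H is 7.06 %, far above D, so this reckoning puts X near 92.9 %.

5. The forecast, slightly lower, gives 92 % for X, 37 % for Z at 2.0 h, south-west as the best change and 99 % after it, saying the X rate “points to E transfer limiting”.

6. The flask gives 95.0 % of X at 8.0 h.

    D → J (k = 0.0160 min⁻¹)
    Z → L (k = 0.0160 min⁻¹)
    J + L → X (k = 0.0260 L mol⁻¹ min⁻¹)
    E ⇌ Z, rate k4*(csat - [Z]) (kL = 1.20 min⁻¹)

7. Z stands at 98.7 % of saturation at 2.0 h, and south-west is the best change, reaching 99.9 %. At 8.0 h the pool H is J, at 4.99 %, with D at 0.0462 % against the 0.0375 % of the count. The same flask read at 3.0 h has had 4.27 half-lives, so the count leaves 5.18 % of D, and the flask holds 5.61 %.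

The runs stem from a simulated flask from invented constants.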